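**Plan**

- Retrosynthesis: remove the O-acetyl group and a triethylsilyl mask on the tertiary alcohol; cut C4–C5 of the hept-2-enoate chain (acetoxy carbon to the CH2 beside the methyl-bearing CH) into an enal and an alkylzinc; cut C2=C3 of the enal half by a Wittig reaction; take the CH2–Zn back through iodide, alcohol and boronate to the isopropenyl group of a p-menthadienol.
- Enabling feature: C4 is the γ-carbon of the 2-alkylidene ester, so it is the formyl carbon of a 4-oxobut-2-enoate. C5 is the terminal carbon of the isopropenyl group on C4 of the 1-methylcyclohex-2-en-1-ol ring, so anti-Markovnikov hydroboration makes it a primary carbon nucleophile while setting C6.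
- Forward: the cyclohexenol ring is bought intact (no ring is made). Terpene half: silylation, hydroboration–oxidation, iodination. Enal half: ylide alkylation, Wittig olefination, acetal hydrolysis. The two C10 halves are joined by a catalytic asymmetric alkylzinc addition, followed by acetylation and desilylation.
- Stereochemistry: both ring centres come from the chiral pool; C6 from ligand-controlled copper hydride hydroboration; C4 from the chiral titanium bis(triflamide) catalyst in the union; the E enoate from the stabilised ylide.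

Key step: step 7

Assumption: dienol 1, (1R,4R)-p-mentha-2,8-dien-1-ol (the cis isomer: methyl cis and hydroxyl trans to isopropenyl), is bought as the single diastereomer; it is the minor dienol of the commercial cis/trans mixture made from (R)-limonene.

Assumption: the hydride face in step 2 is fixed by the ligand and not by the substrate; the ligand antipode written there is taken to give the required epimer, and its mirror image is used if a trial run shows the opposite sense.

**Route**

Step 1
Reactants: 1 (1R,4R)-1-methyl-4-(prop-1-en-2-yl)cyclohex-2-en-1-ol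
Product: 2 triethyl{[(1R,4R)-1-methyl-4-(prop-1-en-2-yl)cyclohex-2-en-1-yl]oxy}silane
Conditions: TESOTf, 2,6-lutidine, CH2Cl2, −78 → 0 °C
Reagents that add atoms: triethylsilyl trifluoromethanesulfonate, CC[Si](CC)(CC)OS(=O)(=O)C(F)(F)F
Why: O-silylation of a tertiary alcohol with a silyl triflate and a hindered base is fast at low temperature, touches no stereocentre, and masks the acidic OH for the iodination and organozinc steps.

Step 2
Reactants: 2 triethyl{[(1R,4R)-1-methyl-4-(prop-1-en-2-yl)cyclohex-2-en-1-yl]oxy}silane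
Product: 4 (2S)-2-[(1R,4R)-4-methyl-4-(triethylsilyloxy)cyclohex-2-en-1-yl]propan-1-ol, via pinacol boronate 3 (not isolated)
Conditions: CuCl (5 mol%), (R)-DTBM-SEGPHOS (5.5 mol%), KOtBu (10 mol%), HBpin (1.2 equiv), toluene, rt; then 3 M NaOH aq, 30% H2O2, THF, 0 °C
Reagents that add atoms: pinacolborane, CC1(C)OBOC1(C)C (the boronate group of 3); hydrogen peroxide, OO (the hydroxyl oxygen of 4)
Why: Copper hydride catalysed anti-Markovnikov hydroboration of an unactivated 1,1-disubstituted alkene puts copper and then boron on the terminal carbon and the new C–H on the face chosen by the bisphosphine (methyl against the branched cyclohexenyl group), the hindered ring alkene stays out, and alkaline peroxide oxidation of the boronate should give the primary alcohol.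

Step 3
Reactants: 4 (2S)-2-[(1R,4R)-4-methyl-4-(triethylsilyloxy)cyclohex-2-en-1-yl]propan-1-ol
Product: 5 triethyl{[(1R,4R)-4-[(2S)-1-iodopropan-2-yl]-1-methylcyclohex-2-en-1-yl]oxy}silane
Conditions: I2, PPh3, imidazole, CH2Cl2, 0 °C → rt
Reagents that add atoms: iodine, [I][I]
Why: Appel-type iodination displaces the activated primary oxygen by SN2 at CH2, so the neighbouring methyl-bearing centre and the buffered tertiary silyl ether should be untouched.

Step 4
Reactants: 6 methyl (triphenyl-λ5-phosphanylidene)acetate; 7 5-bromo-2-methylpent-2-ene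
Product: 9 methyl 6-methyl-2-(triphenyl-λ5-phosphanylidene)hept-5-enoate, via phosphonium bromide 8 (not isolated)
Conditions: MeCN, reflux; then 2 M NaOH aq, CH2Cl2, rt
Reagents that add atoms: none
Why: C-alkylation of the stabilised ylide by the primary bromide (SN2) gives the phosphonium salt, which brief treatment with aqueous hydroxide deprotonates to the α-substituted stabilised ylide.

Step 5
Reactants: 9 methyl 6-methyl-2-(triphenyl-λ5-phosphanylidene)hept-5-enoate; 10 2,2-dimethoxyacetaldehyde (used as its 60% aqueous solution)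
Product: 11 methyl (2E)-4,4-dimethoxy-2-(4-methylpent-3-en-1-yl)but-2-enoate
Conditions: CH2Cl2, rt → 40 °C
Reagents that add atoms: none
Why: Wittig olefination with an α-substituted ester-stabilised ylide is reversible up to the oxaphosphetane and should place the acetal carbon trans to the ester, which is the E trisubstituted enoate of the target.

Step 6
Reactants: 11 methyl (2E)-4,4-dimethoxy-2-(4-methylpent-3-en-1-yl)but-2-enoate
Product: 12 methyl (2E)-2-(4-methylpent-3-en-1-yl)-4-oxobut-2-enoate
Conditions: 1 M HCl aq, THF, 0 °C → rt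
Reagents that add atoms: water, O
Why: Acid-catalysed acetal hydrolysis frees the aldehyde; the E isomer (formyl trans to ester) is the stable geometry of a 4-oxo-2-enoate, and dilute acid at this temperature should leave the remote trisubstituted alkene alone.

Step 7
Reactants: 5 triethyl{[(1R,4R)-4-[(2S)-1-iodopropan-2-yl]-1-methylcyclohex-2-en-1-yl]oxy}silane; 12 methyl (2E)-2-(4-methylpent-3-en-1-yl)-4-oxobut-2-enoate
Product: 15 methyl (2E,4S,6R)-4-hydroxy-2-(4-methylpent-3-en-1-yl)-6-[(1S,4R)-4-methyl-4-(triethylsilyloxy)cyclohex-2-en-1-yl]hept-2-enoate, via dialkylzinc 13 (not isolated), via mixed alkylzinc 14 (not isolated)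
Conditions: 5 (1.5 equiv), Et2Zn (neat, 5 equiv), CuI (copper monoiodide, 0.3 mol%), 50 °C, then evaporate volatiles; Zn(CH2SiMe3)2 (0.75 equiv), Et2O, rt; Ti(OiPr)4 (1.2 equiv), N,N′-[(1R,2R)-cyclohexane-1,2-diyl]bis(trifluoromethanesulfonamide) (8 mol%), 12 (1.0 equiv), Et2O, −20 °C; water quench
Reagents that add atoms: diethylzinc, CC[Zn]CC (the zinc of 13 and 14 only); bis[(trimethylsilyl)methyl]zinc, C[Si](C)(C)C[Zn]C[Si](C)(C)C (zinc and CH2SiMe3 of 14 only); none of these stays in 15
Why: Copper-catalysed iodine–zinc exchange turns the primary iodide into the salt-free dialkylzinc, and comproportionation with Zn(CH2SiMe3)2 gives the mixed reagent in which the trimethylsilylmethyl group does not transfer, so each terpene alkyl is available to the aldehyde. Ti(OiPr)4 and the (1R,2R)-bis(triflamide) form a chiral titanium bis(sulfonamido) Lewis acid that binds the formyl group of 12 and takes the alkyl from zinc; delivery to the Si face of the aldehyde gives the 4S carbinol. The closest known reaction type is the titanium bis(triflamide)-catalysed addition of functionalised dialkylzincs to α,β-unsaturated aldehydes. No ring is closed; the one new stereocentre, C4, is set by the catalyst, because the C6 methyl centre is 1,3 to it and should exert little bias of its own. The step needs 1,2-addition to the aldehyde in preference to conjugate addition to the doubly activated C2=C3 bond and to attack on the methyl ester: alkylzincs do not add to esters or, uncatalysed, to enoates at −20 °C, and the titanium-bound formyl group is the only activated electrophile. The E geometry, with C4 trans to the ester, keeps the new metal alkoxide from lactonising.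

Step 8
Reactants: 15 methyl (2E,4S,6R)-4-hydroxy-2-(4-methylpent-3-en-1-yl)-6-[(1S,4R)-4-methyl-4-(triethylsilyloxy)cyclohex-2-en-1-yl]hept-2-enoate
Product: 16 methyl (2E,4S,6R)-4-(acetyloxy)-2-(4-methylpent-3-en-1-yl)-6-[(1S,4R)-4-methyl-4-(triethylsilyloxy)cyclohex-2-en-1-yl]hept-2-enoate
Conditions: Ac2O, pyridine, 4-(dimethylamino)pyridine (cat.), CH2Cl2, 0 °C → rt
Reagents that add atoms: acetic anhydride, CC(=O)OC(C)=O
Why: Nucleophile-catalysed O-acylation of the secondary allylic alcohol does not break the C4–O bond, so the 4S configuration should be retained, and the silylated tertiary alcohol cannot compete.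

Step 9
Reactants: 16 methyl (2E,4S,6R)-4-(acetyloxy)-2-(4-methylpent-3-en-1-yl)-6-[(1S,4R)-4-methyl-4-(triethylsilyloxy)cyclohex-2-en-1-yl]hept-2-enoate
Product: 17 methyl (2E,4S,6R)-4-(acetyloxy)-6-[(1S,4R)-4-hydroxy-4-methylcyclohex-2-en-1-yl]-2-(4-methylpent-3-en-1-yl)hept-2-enoate
Conditions: HF·pyridine, pyridine, THF, 0 °C → rt
Reagents that add atoms: none
Why: Fluoride-driven Si–O cleavage (desilylation) under pyridine buffering should free the tertiary allylic alcohol without ionising it and without touching the allylic acetate or the methyl ester.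

**Compound list**

1 | (1R,4R)-1-methyl-4-(prop-1-en-2-yl)cyclohex-2-en-1-ol | CC(=C)[C@H]1C=C[C@](C)(O)CC1 | starting material
2 | triethyl{[(1R,4R)-1-methyl-4-(prop-1-en-2-yl)cyclohex-2-en-1-yl]oxy}silane | CC(=C)[C@H]1C=C[C@](C)(O[Si](CC)(CC)CC)CC1 | intermediate
3 | 2-{(2R)-2-[(1S,4R)-4-methyl-4-(triethylsilyloxy)cyclohex-2-en-1-yl]propyl}-4,4,5,5-tetramethyl-1,3,2-dioxaborolane | CC1(C)OB(C[C@@H](C)[C@H]2C=C[C@](C)(O[Si](CC)(CC)CC)CC2)OC1(C)C | intermediate (not isolated)
4 | (2S)-2-[(1R,4R)-4-methyl-4-(triethylsilyloxy)cyclohex-2-en-1-yl]propan-1-ol | OC[C@@H](C)[C@H]1C=C[C@](C)(O[Si](CC)(CC)CC)CC1 | intermediate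
5 | triethyl{[(1R,4R)-4-[(2S)-1-iodopropan-2-yl]-1-methylcyclohex-2-en-1-yl]oxy}silane | IC[C@@H](C)[C@H]1C=C[C@](C)(O[Si](CC)(CC)CC)CC1 | intermediate
6 | methyl (triphenyl-λ5-phosphanylidene)acetate | COC(=O)C=P(c1ccccc1)(c1ccccc1)c1ccccc1 | starting material
7 | 5-bromo-2-methylpent-2-ene | CC(C)=CCCBr | starting material
8 | (1-methoxy-6-methyl-1-oxohept-5-en-2-yl)triphenylphosphonium bromide | COC(=O)C(CCC=C(C)C)[P+](c1ccccc1)(c1ccccc1)c1ccccc1.[Br-] | intermediate (not isolated)
9 | methyl 6-methyl-2-(triphenyl-λ5-phosphanylidene)hept-5-enoate | COC(=O)C(CCC=C(C)C)=P(c1ccccc1)(c1ccccc1)c1ccccc1 | intermediate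
10 | 2,2-dimethoxyacetaldehyde | COC(OC)C=O | starting material
11 | methyl (2E)-4,4-dimethoxy-2-(4-methylpent-3-en-1-yl)but-2-enoate | COC(=O)/C(=C/C(OC)OC)CCC=C(C)C | intermediate
12 | methyl (2E)-2-(4-methylpent-3-en-1-yl)-4-oxobut-2-enoate | COC(=O)/C(=C/C=O)CCC=C(C)C | intermediate
13 | bis{(2S)-2-[(1R,4R)-4-methyl-4-(triethylsilyloxy)cyclohex-2-en-1-yl]propyl}zinc | [Zn](C[C@@H](C)[C@H]1C=C[C@](C)(O[Si](CC)(CC)CC)CC1)C[C@@H](C)[C@H]1C=C[C@](C)(O[Si](CC)(CC)CC)CC1 | intermediate (not isolated)
14 | {(2S)-2-[(1R,4R)-4-methyl-4-(triethylsilyloxy)cyclohex-2-en-1-yl]propyl}[(trimethylsilyl)methyl]zinc | C[Si](C)(C)C[Zn]C[C@@H](C)[C@H]1C=C[C@](C)(O[Si](CC)(CC)CC)CC1 | intermediate (not isolated)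
15 | methyl (2E,4S,6R)-4-hydroxy-2-(4-methylpent-3-en-1-yl)-6-[(1S,4R)-4-methyl-4-(triethylsilyloxy)cyclohex-2-en-1-yl]hept-2-enoate | COC(=O)/C(=C/[C@H](C[C@@H](C)[C@H]1C=C[C@](C)(O[Si](CC)(CC)CC)CC1)O)CCC=C(C)C | intermediate
16 | methyl (2E,4S,6R)-4-(acetyloxy)-2-(4-methylpent-3-en-1-yl)-6-[(1S,4R)-4-methyl-4-(triethylsilyloxy)cyclohex-2-en-1-yl]hept-2-enoate | COC(=O)/C(=C/[C@H](C[C@@H](C)[C@H]1C=C[C@](C)(O[Si](CC)(CC)CC)CC1)OC(C)=O)CCC=C(C)C | intermediate
17 | methyl (2E,4S,6R)-4-(acetyloxy)-6-[(1S,4R)-4-hydroxy-4-methylcyclohex-2-en-1-yl]-2-(4-methylpent-3-en-1-yl)hept-2-enoate | COC(=O)/C(=C/[C@H](C[C@@H](C)[C@H]1C=C[C@](C)(O)CC1)OC(C)=O)CCC=C(C)C | target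

**Totals**

Total step count: 9.
Longest linear sequence: 6 steps (steps 1, 2, 3, 7, 8, 9; the enal branch, steps 4, 5, 6, 7, 8, 9, is equally long).

**Steps most likely to fail**

Step 7. What may go wrong: incomplete iodine–zinc exchange at the β-branched primary iodide, reduction of the aldehyde by β-hydride transfer from the alkylzinc, conjugate addition to the doubly activated alkene, or weak facial selectivity on a 4-oxo-enoate. The fallback gives up reagent control in the C–C bond formation and sets C4 afterwards. It sets out from iodide 5 and aldehyde 12. Iodine–lithium exchange of 5 (t-BuLi, Et2O, −78 °C), transmetalation with CeCl3 and addition of the organocerium to 12 at −78 °C should give the carbinol without face control, methyl (2E,6R)-4-hydroxy-2-(4-methylpent-3-en-1-yl)-6-[(1S,4R)-4-methyl-4-(triethylsilyloxy)cyclohex-2-en-1-yl]hept-2-enoate as both C4 epimers F1. Dess–Martin oxidation (CH2Cl2, NaHCO3, rt) should give the enone methyl (2E,6R)-2-(4-methylpent-3-en-1-yl)-6-[(1S,4R)-4-methyl-4-(triethylsilyloxy)cyclohex-2-en-1-yl]-4-oxohept-2-enoate F2. Corey–Bakshi–Shibata reduction of F2 with catecholborane and the (R)-B-methyl oxazaborolidine derived from diphenylprolinol (toluene, −78 °C), with the alkenyl group as the large substituent, should return to 15.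

Step 2. What may go wrong: poor facial selectivity in the hydrocupration if the ligand is mismatched with the neighbouring ring stereocentre, or slow turnover at the alkene beside the ring CH. The fallback replaces catalyst control by separation of epimers as crystalline esters. It sets out from silyl ether 2. Hydroboration with 9-borabicyclo[3.3.1]nonane (THF, rt) and alkaline peroxide oxidation should give 2-[(1R,4R)-4-methyl-4-(triethylsilyloxy)cyclohex-2-en-1-yl]propan-1-ol as both C2 epimers F3. Acylation with 3,5-dinitrobenzoyl chloride (pyridine, CH2Cl2) should give 2-[(1R,4R)-4-methyl-4-(triethylsilyloxy)cyclohex-2-en-1-yl]propyl 3,5-dinitrobenzoate as both C2 epimers F4. Fractional crystallisation or chromatography should deliver the single epimer (2S)-2-[(1R,4R)-4-methyl-4-(triethylsilyloxy)cyclohex-2-en-1-yl]propyl 3,5-dinitrobenzoate F5, and methanolysis (K2CO3, MeOH, rt) returns to 4.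

Step 4. What may go wrong: slow C-alkylation of the weakly nucleophilic stabilised ylide by an unactivated bromide, with competing O-alkylation or loss of HBr from the bromide. The fallback changes the olefination reagent to a phosphonate. It sets out from bromide 7. Alkylation of sodium trimethyl phosphonoacetate (NaH, DMF, 60 °C) with 7 should give methyl 2-(dimethoxyphosphoryl)-6-methylhept-5-enoate F6. Horner–Wadsworth–Emmons reaction of F6 with 10 (NaH, THF, 0 °C → rt) should give the enoate with the E isomer predominant, and chromatography returns pure 11.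

**Further compounds**

F1 | step 7 | methyl (2E,6R)-4-hydroxy-2-(4-methylpent-3-en-1-yl)-6-[(1S,4R)-4-methyl-4-(triethylsilyloxy)cyclohex-2-en-1-yl]hept-2-enoate, both C4 epimers | COC(=O)/C(=C/C(O)C[C@@H](C)[C@H]1C=C[C@](C)(O[Si](CC)(CC)CC)CC1)CCC=C(C)C
F2 | step 7 | methyl (2E,6R)-2-(4-methylpent-3-en-1-yl)-6-[(1S,4R)-4-methyl-4-(triethylsilyloxy)cyclohex-2-en-1-yl]-4-oxohept-2-enoate | COC(=O)/C(=C/C(=O)C[C@@H](C)[C@H]1C=C[C@](C)(O[Si](CC)(CC)CC)CC1)CCC=C(C)C
F3 | step 2 | 2-[(1R,4R)-4-methyl-4-(triethylsilyloxy)cyclohex-2-en-1-yl]propan-1-ol, both C2 epimers | OCC(C)[C@H]1C=C[C@](C)(O[Si](CC)(CC)CC)CC1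
F4 | step 2 | 2-[(1R,4R)-4-methyl-4-(triethylsilyloxy)cyclohex-2-en-1-yl]propyl 3,5-dinitrobenzoate, both C2 epimers | O=C(OCC(C)[C@H]1C=C[C@](C)(O[Si](CC)(CC)CC)CC1)c1cc(cc(c1)[N+](=O)[O-])[N+](=O)[O-]
F5 | step 2 | (2S)-2-[(1R,4R)-4-methyl-4-(triethylsilyloxy)cyclohex-2-en-1-yl]propyl 3,5-dinitrobenzoate | O=C(OC[C@@H](C)[C@H]1C=C[C@](C)(O[Si](CC)(CC)CC)CC1)c1cc(cc(c1)[N+](=O)[O-])[N+](=O)[O-]
F6 | step 4 | methyl 2-(dimethoxyphosphoryl)-6-methylhept-5-enoate | COC(=O)C(CCC=C(C)C)P(=O)(OC)OC
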